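**Plan**

1. Numbering used here: C14 is the ring CH, C15 the carbinol carbon, and the ring runs C14–C1H2–C2H=C3(C20H2OH)–C4–C5–C6H=C7(Me)–C8–C9–C10H=C11(Me)–C12–C13–C14. The retrosynthesis cuts the ring at C11–C12 (the sp2–sp3 bond at the only Z olefin) and at C2=C3, with C2 as a one-carbon ylide linchpin on C1; this gives two C12 halves.
2. Half A (C1, C12–C19): nerol is epoxidised (Sharpless) and the epoxide is opened anti at C14 by a vinyl copper reagent. The vinyl group is the latent C13–C12 bridge; the CH2OH arm becomes C1 and is extended by C2 as a phosphonium salt.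
3. Half B (C3–C11, C20): geranyl bromide and silyloxyacetone give an α-silyloxy ketone. The E C6=C7 olefin is bought; the Z C10=C11 unit is installed as a (Z)-iodoalkene by an iodo-Wittig reaction.
4. Forward: the halves are joined at C2=C3 by a Wittig reaction in which the C20 oxygen of the ketone steers C1 cis to C20. The 14-membered ring is then closed by hydroboration of the C14 vinyl group and intramolecular B-alkyl Suzuki–Miyaura coupling onto C11.
5. Stereochemistry: C15 comes from the tartrate-controlled epoxidation and C14 from SN2 inversion in the epoxide opening. Each of the three ring olefins is fixed by a geometry-determining step, with no metathesis and no equilibration.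
6. Enabling feature: in the 14-membered ring, the stereocentre C14 is separated from the sp2 carbon C11 of the Z olefin by exactly two CH2 groups (C13, C12). The vinyl group that sets C14 therefore becomes, after anti-Markovnikov hydroboration, the C12 nucleophile that closes the ring.

Key step: step 12

Remark: nerol and geranyl bromide are taken as the single (Z) and (E) isomers, and L-(+)-tartrate is taken to deliver oxygen to the face of nerol that gives the (2S,3R)-epoxide.

**Step 1**
Reactants: 1 nerol, (2Z)-3,7-dimethylocta-2,6-dien-1-ol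
Product: 2 [(2S,3R)-3-methyl-3-(4-methylpent-3-en-1-yl)oxiran-2-yl]methanol
Conditions: Ti(OiPr)4 (cat.), L-(+)-diethyl tartrate (cat.), t-BuOOH, 4 Å MS, CH2Cl2, −20 °C
Reagents that add atoms: tert-butyl hydroperoxide, CC(C)(C)OO
Why: Sharpless asymmetric epoxidation; the Ti–tartrate complex binds only the allylic alcohol, so the 2,3-olefin reacts and the 6,7-olefin does not, and L-(+)-tartrate should deliver oxygen to the face that gives the (2S,3R)-epoxide, which fixes the future C15 as R.

**Step 2**
Reactants: 2 [(2S,3R)-3-methyl-3-(4-methylpent-3-en-1-yl)oxiran-2-yl]methanol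
Product: 3 (2R,3R)-2-ethenyl-3,7-dimethyloct-6-ene-1,3-diol
Conditions: CH2=CHMgBr (excess), CuI (cat.), THF, −30→0 °C; aq. NH4Cl
Reagents that add atoms: vinylmagnesium bromide, C=C[Mg]Br
Why: Copper-catalysed Grignard opening of a 2,3-epoxy alcohol; C3 is fully substituted, so the vinyl group should attack C2 by SN2 with inversion, giving the 1,3-diol with C14 (R) set against C15 (R) as the anti adduct of carbon and oxygen across the former (Z)-olefin (any 1,2-diol from a Payne-rearranged epoxide can be removed by a periodate wash).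

**Step 3**
Reactants: 3 (2R,3R)-2-ethenyl-3,7-dimethyloct-6-ene-1,3-diol
Product: 5 (2S,3R)-2-ethenyl-1-iodo-3,7-dimethyloct-6-en-3-ol, via primary mesylate 4 (not isolated)
Conditions: MsCl, Et3N, CH2Cl2, −20 °C; then NaI, acetone, 55 °C
Reagents that add atoms: sodium iodide, [Na+].[I-]; methanesulfonyl chloride, CS(=O)(=O)Cl (retained only in intermediate 4)
Why: Primary-selective mesylation followed by Finkelstein SN2 with iodide, chosen over I2-based methods so that no electrophilic iodine meets the tertiary alcohol and the C18=C19 olefin (iodoetherification).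

**Step 4**
Reactants: 5 (2S,3R)-2-ethenyl-1-iodo-3,7-dimethyloct-6-en-3-ol
Product: 6 triethyl{[(2S,3R)-2-ethenyl-1-iodo-3,7-dimethyloct-6-en-3-yl]oxy}silane
Conditions: Et3SiOTf, 2,6-lutidine, CH2Cl2, −78→0 °C
Reagents that add atoms: triethylsilyl trifluoromethanesulfonate, CC[Si](CC)(CC)OS(=O)(=O)C(F)(F)F
Why: Silyl triflate/lutidine silylation of the hindered tertiary alcohol, which removes the acidic proton and the 1,3-hydroxy-iodide relationship (oxetane formation, Grob fragmentation) before the basic ylide steps.

**Step 5**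
Reactants: 6 triethyl{[(2S,3R)-2-ethenyl-1-iodo-3,7-dimethyloct-6-en-3-yl]oxy}silane
Product: 7 [(3S,4R)-3-ethenyl-4,8-dimethyl-4-(triethylsilyloxy)non-7-en-1-yl]triphenylphosphonium iodide
Conditions: Ph3P=CH2 (from Ph3PCH3Br, NaHMDS, THF, 0 °C), then 6, THF, −78 °C→rt
Reagents that add atoms: methylenetriphenylphosphorane, C=P(c1ccccc1)(c1ccccc1)c1ccccc1
Why: C-Alkylation of a non-stabilised phosphorus ylide by a primary iodide (SN2) inserts C2 and gives the homologous phosphonium salt directly; the ylide is a soft, weakly basic carbon nucleophile, so substitution should win over E2 at the β-branched CH2I, and neither stereocentre is touched.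

**Step 6**
Reactants: 8 1-(tert-butyldimethylsilyloxy)propan-2-one
Product: 9 1-(tert-butyldimethylsilyloxy)propan-2-one N,N-dimethylhydrazone (C=N isomers)
Conditions: Me2NNH2, AcOH (cat.), EtOH, 60 °C
Reagents that add atoms: 1,1-dimethylhydrazine, CN(C)N
Why: Hydrazone condensation, which masks the ketone and allows a clean, regioselective mono-alkylation through the azaenolate.

**Step 7**
Reactants: 9 1-(tert-butyldimethylsilyloxy)propan-2-one N,N-dimethylhydrazone; 10 geranyl bromide, (2E)-1-bromo-3,7-dimethylocta-2,6-diene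
Product: 12 (5E)-1-(tert-butyldimethylsilyloxy)-6,10-dimethylundeca-5,9-dien-2-one, via alkylated hydrazone 11 (not isolated)
Conditions: LDA, THF, −78→0 °C; 10, −78 °C→rt; then sat. aq. oxalic acid, Et2O, rt
Reagents that add atoms: water, O
Why: Azaenolate alkylation; LDA should deprotonate the less substituted, non-oxygenated α-carbon (the CH3; the bulky OTBS group does not chelate), SN2 at the primary allylic bromide keeps the E geometry, and biphasic oxalic acid hydrolyses the hydrazone without loss of the silyl ether.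

**Step 8**
Reactants: 12 (5E)-1-(tert-butyldimethylsilyloxy)-6,10-dimethylundeca-5,9-dien-2-one
Product: 14 (5E)-1-(tert-butyldimethylsilyloxy)-8-(3,3-dimethyloxiran-2-yl)-6-methyloct-5-en-2-one (racemic at the oxirane CH), via bromohydrin 13 (not isolated)
Conditions: NBS, THF/H2O, 0 °C; then K2CO3, MeOH, 0 °C
Reagents that add atoms: water, O; N-bromosuccinimide, O=C1CCC(=O)N1Br (bromine retained only in intermediate 13)
Why: Bromohydrin formation in aqueous THF should favour the more exposed terminal trisubstituted olefin over the internal one, and carbonate closes the bromohydrin to the epoxide by intramolecular SN2; the new stereocentre is racemic and is destroyed in step 9.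

**Step 9**
Reactants: 14 (5E)-1-(tert-butyldimethylsilyloxy)-8-(3,3-dimethyloxiran-2-yl)-6-methyloct-5-en-2-one
Product: 15 (4E)-9-(tert-butyldimethylsilyloxy)-4-methyl-8-oxonon-4-enal
Conditions: H5IO6, THF/H2O, 0 °C
Reagents that add atoms: none
Why: Periodic acid hydrolyses the epoxide to the diol and cleaves it (glycol cleavage) to the aldehyde and acetone; the ketone, the silyl ether and the trisubstituted olefin should be inert.

**Step 10**
Reactants: 15 (4E)-9-(tert-butyldimethylsilyloxy)-4-methyl-8-oxonon-4-enal
Product: 16 (5E,9Z)-1-(tert-butyldimethylsilyloxy)-10-iodo-6-methylundeca-5,9-dien-2-one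
Conditions: EtPPh3I, n-BuLi, THF, rt; I2, −78 °C; NaHMDS, −20 °C; then 15, −78 °C
Reagents that add atoms: (1-iodoethylidene)triphenylphosphorane, CC(I)=P(c1ccccc1)(c1ccccc1)c1ccccc1
Why: Stork–Zhao-type Wittig olefination with the α-iodo ylide, which should react with the aldehyde in preference to the ketone at −78 °C and give the (Z)-2-iodoalk-2-ene (iodine cis to the chain) through kinetic cis-oxaphosphetane formation.

**Step 11**
Reactants: 7 [(3S,4R)-3-ethenyl-4,8-dimethyl-4-(triethylsilyloxy)non-7-en-1-yl]triphenylphosphonium iodide; 16 (5E,9Z)-1-(tert-butyldimethylsilyloxy)-10-iodo-6-methylundeca-5,9-dien-2-one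
Product: 18 (3S,5Z,9E,13Z)-6-[(tert-butyldimethylsilyloxy)methyl]-14-iodo-10-methyl-3-[(2R)-6-methyl-2-(triethylsilyloxy)hept-5-en-2-yl]pentadeca-1,5,9,13-tetraene, via phosphorus ylide 17 (not isolated)
Conditions: KHMDS, THF, −78 °C; then 16, −78→0 °C
Reagents that add atoms: none
Why: Wittig olefination of an α-silyloxy ketone with a non-stabilised ylide under salt-free kinetic conditions; in this reaction class the ylide substituent (C1) ends up on the side of the oxygen-bearing CH2 (C20) and not of the alkyl CH2 (C4), which should give C2=C3 with C1 cis to C20 (CIP Z, ring-trans), while the iodoalkene and both silyl ethers are inert.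

**Step 12**
Reactants: 18 (3S,5Z,9E,13Z)-6-[(tert-butyldimethylsilyloxy)methyl]-14-iodo-10-methyl-3-[(2R)-6-methyl-2-(triethylsilyloxy)hept-5-en-2-yl]pentadeca-1,5,9,13-tetraene
Product: 20 (1Z,5E,9Z,12R)-9-[(tert-butyldimethylsilyloxy)methyl]-1,5-dimethyl-12-[(2R)-6-methyl-2-(triethylsilyloxy)hept-5-en-2-yl]cyclotetradeca-1,5,9-triene, via B-alkyl-9-BBN adduct 19 (not isolated)
Conditions: 9-BBN-H, THF, 0 °C→rt; then slow addition to PdCl2(dppf) (cat.), Ph3As, Cs2CO3, DMF/THF/H2O, 50 °C, high dilution (ca. 1 mM)
Reagents that add atoms: 9-borabicyclo[3.3.1]nonane, B1C2CCCC1CCC2 (boron retained only in intermediate 19)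
Why: 9-BBN adds anti-Markovnikov to the only monosubstituted olefin (the C14 vinyl group) and puts boron on C12, while the three trisubstituted olefins and the iodoalkene are too hindered to react; under base the borane becomes a borate, Pd(0) inserts into the C11–I bond with retention, C12 passes from boron to palladium and reductive elimination forms C11–C12. The closest known reaction type is the intramolecular B-alkyl Suzuki–Miyaura macrocyclisation of an ω-alkenyl (Z)-2-iodoalk-2-ene. The one ring closed is the 14-membered carbocycle, formed head-to-tail by C(sp3)–C(sp2) coupling between C12 and C11 of an acyclic precursor. No stereocentre is formed: C14 and C15 are spectators, and the 10Z geometry is that of the iodoalkene, carried through oxidative addition and reductive elimination with retention, so the ring olefin cannot form as the E isomer. The step needs chemoselective hydroboration, which the unique terminal vinyl group on C14 secures, and ring closure in preference to intermolecular coupling, which slow addition at high dilution and an essentially strain-free 14-membered ring with two ring-trans olefins (C2=C3, C6=C7) already in place should secure.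

**Step 13**
Reactants: 20 (1Z,5E,9Z,12R)-9-[(tert-butyldimethylsilyloxy)methyl]-1,5-dimethyl-12-[(2R)-6-methyl-2-(triethylsilyloxy)hept-5-en-2-yl]cyclotetradeca-1,5,9-triene
Product: 21 (2R)-2-[(1R,3Z,7E,11Z)-4-(hydroxymethyl)-8,12-dimethylcyclotetradeca-3,7,11-trien-1-yl]-6-methylhept-5-en-2-ol (target)
Conditions: Bu4NF, THF, 0→40 °C
Reagents that add atoms: none
Why: Fluoride cleaves both Si–O bonds (the primary allylic TBS ether quickly, the tertiary TES ether on warming); no other group in the molecule reacts with fluoride, so the stereocentres and olefin geometries are unchanged.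

**Compound list**

1 | nerol, (2Z)-3,7-dimethylocta-2,6-dien-1-ol | CC(C)=CCC/C(C)=C\CO | starting material
2 | [(2S,3R)-3-methyl-3-(4-methylpent-3-en-1-yl)oxiran-2-yl]methanol | OC[C@@H]1O[C@]1(C)CCC=C(C)C | intermediate
3 | (2R,3R)-2-ethenyl-3,7-dimethyloct-6-ene-1,3-diol | CC(C)=CCC[C@@](C)(O)[C@H](C=C)CO | intermediate
4 | (2R,3R)-2-ethenyl-3-hydroxy-3,7-dimethyloct-6-en-1-yl methanesulfonate | CC(C)=CCC[C@@](C)(O)[C@H](C=C)COS(C)(=O)=O | intermediate (not isolated)
5 | (2S,3R)-2-ethenyl-1-iodo-3,7-dimethyloct-6-en-3-ol | CC(C)=CCC[C@@](C)(O)[C@H](C=C)CI | intermediate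
6 | triethyl{[(2S,3R)-2-ethenyl-1-iodo-3,7-dimethyloct-6-en-3-yl]oxy}silane | CC(C)=CCC[C@@](C)(O[Si](CC)(CC)CC)[C@H](C=C)CI | intermediate
7 | [(3S,4R)-3-ethenyl-4,8-dimethyl-4-(triethylsilyloxy)non-7-en-1-yl]triphenylphosphonium iodide | CC(C)=CCC[C@@](C)(O[Si](CC)(CC)CC)[C@H](C=C)CC[P+](c1ccccc1)(c1ccccc1)c1ccccc1.[I-] | intermediate
8 | 1-(tert-butyldimethylsilyloxy)propan-2-one | CC(=O)CO[Si](C)(C)C(C)(C)C | starting material
9 | 1-(tert-butyldimethylsilyloxy)propan-2-one N,N-dimethylhydrazone (C=N isomers) | CC(CO[Si](C)(C)C(C)(C)C)=NN(C)C | intermediate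
10 | geranyl bromide, (2E)-1-bromo-3,7-dimethylocta-2,6-diene | CC(C)=CCC/C(C)=C/CBr | starting material
11 | N,N-dimethylhydrazone of 12 (C=N isomers) | CC(C)=CCC/C(C)=C/CCC(CO[Si](C)(C)C(C)(C)C)=NN(C)C | intermediate (not isolated)
12 | (5E)-1-(tert-butyldimethylsilyloxy)-6,10-dimethylundeca-5,9-dien-2-one | CC(C)=CCC/C(C)=C/CCC(=O)CO[Si](C)(C)C(C)(C)C | intermediate
13 | (5E)-9-bromo-1-(tert-butyldimethylsilyloxy)-10-hydroxy-6,10-dimethylundec-5-en-2-one (racemic at C9) | CC(C)(O)C(Br)CC/C(C)=C/CCC(=O)CO[Si](C)(C)C(C)(C)C | intermediate (not isolated)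
14 | (5E)-1-(tert-butyldimethylsilyloxy)-8-(3,3-dimethyloxiran-2-yl)-6-methyloct-5-en-2-one (racemic at the oxirane CH) | CC1(C)OC1CC/C(C)=C/CCC(=O)CO[Si](C)(C)C(C)(C)C | intermediate
15 | (4E)-9-(tert-butyldimethylsilyloxy)-4-methyl-8-oxonon-4-enal | O=CCC/C(C)=C/CCC(=O)CO[Si](C)(C)C(C)(C)C | intermediate
16 | (5E,9Z)-1-(tert-butyldimethylsilyloxy)-10-iodo-6-methylundeca-5,9-dien-2-one | C/C(I)=C/CC/C(C)=C/CCC(=O)CO[Si](C)(C)C(C)(C)C | intermediate
17 | [(3S,4R)-3-ethenyl-4,8-dimethyl-4-(triethylsilyloxy)non-7-en-1-ylidene]triphenylphosphorane | CC(C)=CCC[C@@](C)(O[Si](CC)(CC)CC)[C@H](C=C)CC=P(c1ccccc1)(c1ccccc1)c1ccccc1 | intermediate (not isolated)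
18 | (3S,5Z,9E,13Z)-6-[(tert-butyldimethylsilyloxy)methyl]-14-iodo-10-methyl-3-[(2R)-6-methyl-2-(triethylsilyloxy)hept-5-en-2-yl]pentadeca-1,5,9,13-tetraene | CC(C)=CCC[C@@](C)(O[Si](CC)(CC)CC)[C@H](C=C)C/C=C(\CO[Si](C)(C)C(C)(C)C)CC/C=C(\C)CC/C=C(/C)I | intermediate
19 | 9-BBN adduct of 18 at the terminal vinyl carbon (boron on C12; C14 and C15 as in 18) | CC(C)=CCC[C@@](C)(O[Si](CC)(CC)CC)[C@H](CCB1C2CCCC1CCC2)C/C=C(\CO[Si](C)(C)C(C)(C)C)CC/C=C(\C)CC/C=C(/C)I | intermediate (not isolated)
20 | (1Z,5E,9Z,12R)-9-[(tert-butyldimethylsilyloxy)methyl]-1,5-dimethyl-12-[(2R)-6-methyl-2-(triethylsilyloxy)hept-5-en-2-yl]cyclotetradeca-1,5,9-triene | CC(C)=CCC[C@@](C)(O[Si](CC)(CC)CC)[C@H]1C/C=C(\CO[Si](C)(C)C(C)(C)C)CC/C=C(\C)CC/C=C(/C)CC1 | intermediate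
21 | (2R)-2-[(1R,3Z,7E,11Z)-4-(hydroxymethyl)-8,12-dimethylcyclotetradeca-3,7,11-trien-1-yl]-6-methylhept-5-en-2-ol | CC(C)=CCC[C@@](C)(O)[C@H]1C/C=C(\CO)CC/C=C(\C)CC/C=C(/C)CC1 | target

**Totals**

Total step count: 13.
Longest linear sequence: 8 steps (steps 1–5, then 11–13; the ketone branch, steps 6–10 then 11–13, is equally long).

**Steps most likely to fail**

1. Step 12 (macrocyclisation). Ring closure may lose to intermolecular coupling (oligomers), the borate may be protodeboronated, or the alkylpalladium may undergo β-hydride elimination. The fallback sets out from 18 and returns at 20. Hydroboration of 18 with 9-BBN and oxidative work-up (NaOH, H2O2) should give the primary C12 alcohol F1. Iodine, PPh3 and imidazole should convert it into the primary alkyl iodide F2. Zinc dust with LiCl in THF should insert into the alkyl C–I bond only, giving the alkylzinc iodide F3. Slow addition of F3 to a Pd(0)/phosphine catalyst should close C11–C12 by an intramolecular Negishi coupling to give 20. This replaces the in-situ borane by an isolable precursor and a base-free, water-free transmetalation.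

2. Step 5 (ylide alkylation). E2 loss of HI across C1–C14 may compete with substitution at the β-branched CH2I, substitution may be slow, and ylide exchange may lead to double alkylation. The fallback sets out from 6 and returns at 7. Iodine–lithium exchange on 6 (t-BuLi, Et2O, −78 °C) and trapping with paraformaldehyde should give the homologous primary alcohol F4. Iodine, PPh3 and imidazole should give the unhindered primary iodide F5. Heating F5 with PPh3 in MeCN should give 7 by ordinary quaternisation.

3. Step 11 (Wittig union). Geometric control in oxaphosphetane formation may be poor (E/Z mixture at C2=C3), or the basic ylide may enolise the ketone. The fallback sets out from 7 and 16 and returns at 18. Alkaline hydrolysis of 7 (aq. NaOH, heat) should give the alkyldiphenylphosphine oxide F6. Lithiation (n-BuLi, THF, −78 °C) and addition to 16 should give the β-hydroxy phosphine oxides F7, which are stable and separable by chromatography. The diastereomers in which C1 and C20 lie on the same side when P and O are syn are treated with KH in DMF; the stereospecific syn-elimination (Horner–Wittig) should give 18 as a single geometric isomer.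

**Further compounds**

F1 | step 12 | primary alcohol from anti-Markovnikov hydration of the vinyl group of 18 (OH on C12) | CC(C)=CCC[C@@](C)(O[Si](CC)(CC)CC)[C@H](CCO)C/C=C(\CO[Si](C)(C)C(C)(C)C)CC/C=C(\C)CC/C=C(/C)I
F2 | step 12 | primary alkyl iodide from F1 (iodine on C12) | CC(C)=CCC[C@@](C)(O[Si](CC)(CC)CC)[C@H](CCI)C/C=C(\CO[Si](C)(C)C(C)(C)C)CC/C=C(\C)CC/C=C(/C)I
F3 | step 12 | alkylzinc iodide from F2 (zinc on C12) | CC(C)=CCC[C@@](C)(O[Si](CC)(CC)CC)[C@H](CC[Zn]I)C/C=C(\CO[Si](C)(C)C(C)(C)C)CC/C=C(\C)CC/C=C(/C)I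
F4 | step 5 | (3S,4R)-3-ethenyl-4,8-dimethyl-4-(triethylsilyloxy)non-7-en-1-ol | CC(C)=CCC[C@@](C)(O[Si](CC)(CC)CC)[C@H](C=C)CCO
F5 | step 5 | (3S,4R)-3-ethenyl-1-iodo-4,8-dimethyl-4-(triethylsilyloxy)non-7-ene | CC(C)=CCC[C@@](C)(O[Si](CC)(CC)CC)[C@H](C=C)CCI
F6 | step 11 | [(3S,4R)-3-ethenyl-4,8-dimethyl-4-(triethylsilyloxy)non-7-en-1-yl]diphenylphosphine oxide | CC(C)=CCC[C@@](C)(O[Si](CC)(CC)CC)[C@H](C=C)CCP(=O)(c1ccccc1)c1ccccc1
F7 | step 11 | β-hydroxy phosphine oxide adducts of F6 and 16 (Ph2P(O) on C2, OH on C3; diastereomers at C2 and C3, separated) | CC(C)=CCC[C@@](C)(O[Si](CC)(CC)CC)[C@H](C=C)CC(P(=O)(c1ccccc1)c1ccccc1)C(O)(CO[Si](C)(C)C(C)(C)C)CC/C=C(\C)CC/C=C(/C)I
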